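**Retrosynthetic overview**

1. Numbering used throughout: furanone O1–C1(=C2H)–C3(=O)–C4(Me); ylidene C5=C6; butenolide C6–O–C12(=O)–C11(C13H2OAc)=C7; C8 (ester carbinol), C9, C10 (CHMe). The last bonds made are the C8 ester (Yamaguchi), C11–C13 (Stille hydroxymethylation of C11–Br) and the acetate.
2. The nine-membered oxacycle is closed at C7–C8 by an intramolecular Nozaki–Hiyama–Kishi reaction of a β-bromobutenolide. C5–C6 comes from a vinylogous Mukaiyama aldol of 3,4-dibromofuran-2(5H)-one, and C5=C6 is formed by E1cB only after ring closure, so that it can only be cis within the ring.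
3. The furanone ring is first made two atoms too small, as the Sharpless oxirane (O, C4, C3) of a 2,4-dienol. It is expanded by the vinyl carbons C2 and C1 (copper-catalysed vinyl oxirane to 2,5-dihydrofuran rearrangement) and then oxidized at C3 (singlet-oxygen ene reaction and dehydration).
4. Enabling feature: the ring oxygen sits on the fully substituted C4, and its neighbour C3 is allylic to C2=C1. Heterolysis of the strained allylic C3–O bond gives an allyl cation over C3–C2–C1, on which the C4 alkoxide recloses at C1; the C4–O bond set by the epoxidation is never broken.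
5. Order of ring formation: oxirane, then five-membered O-ring (ring expansion), then the butenolide (brought in ready-made), then the nine-membered ring. Stereocentres: C10 by Evans alkylation, C4 by Sharpless epoxidation, C8 in the ring closure.

Key step: step 8

Remark on the chemistry (assumption): the Nozaki–Hiyama–Kishi ring closure (step 14) is written for the 8S carbinol as the major epimer; this is the one stereocentre not secured by reagent control, and a reagent-controlled correction is given as a fallback.

**Route**

Step 1
Reactants: 1 (R)-4-benzyl-3-propanoyl-1,3-oxazolidin-2-one; 2 allyl iodide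
Product: 3 (R)-4-benzyl-3-[(2S)-2-methylpent-4-enoyl]-1,3-oxazolidin-2-one
Conditions: NaN(SiMe3)2, THF, −78 °C; then 2, −78 to −40 °C
Reagents that add atoms: none
Why: Evans asymmetric alkylation – the chelated Z-sodium enolate should be allylated on the face opposite the benzyl group of the (R)-auxiliary, which sets the future C10 as S.

Step 2
Reactants: 3
Product: 4 (2S)-2-methylpent-4-en-1-ol
Conditions: LiBH4, H2O (1 equiv), Et2O, 0 °C
Reagents that add atoms: none
Why: Reductive cleavage of the N-acyl oxazolidinone at the exocyclic carbonyl should release the primary alcohol without touching the α-stereocentre and return the auxiliary.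

Step 3
Reactants: 4
Product: 5 (2S)-2-methylpent-4-enal
Conditions: Dess–Martin periodinane, pyridine, CH2Cl2, 0 °C to rt; filtered solution used directly
Reagents that add atoms: none
Why: Dess–Martin oxidation under buffered, non-basic conditions should give the α-branched aldehyde without epimerization, and the volatile product is carried on in solution.

Step 4
Reactants: 5; 6 ethyl (2E)-4-(diethoxyphosphoryl)-2-methylbut-2-enoate
Product: 7 ethyl (2E,4E,6S)-2,6-dimethylnona-2,4,8-trienoate
Conditions: 6, LiN(SiMe3)2, THF, −78 °C; then 5, −78 to 0 °C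
Reagents that add atoms: none
Why: Vinylogous Horner–Wadsworth–Emmons olefination with the stabilized γ-phosphono anion should form the new C1=C2 bond E while the reagent keeps its 2E geometry, the low temperature protecting the α-stereocentre (C10).

Step 5
Reactants: 7
Product: 8 (2E,4E,6S)-2,6-dimethylnona-2,4,8-trien-1-ol
Conditions: i-Bu2AlH, CH2Cl2, −78 °C; Rochelle salt work-up
Reagents that add atoms: none
Why: 1,2-Reduction of the conjugated ester with i-Bu2AlH gives the allylic alcohol that directs the epoxidation.

Step 6
Reactants: 8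
Product: 9 [(2S,3S)-2-methyl-3-[(1E,3S)-3-methylhexa-1,5-dien-1-yl]oxiran-2-yl]methanol
Conditions: Ti(OiPr)4 (10 mol %), L-(+)-diethyl tartrate (12 mol %), t-BuOOH, 4 Å molecular sieves, CH2Cl2, −20 °C
Reagents that add atoms: tert-butyl hydroperoxide, CC(C)(C)OO
Why: Sharpless asymmetric epoxidation – only the allylic C3=C4 alkene is bound to the titanium tartrate, and L-(+)-diethyl tartrate should deliver oxygen to the face that gives the (2S,3S)-oxirane, which sets C4 (and the transient C3) by reagent control, independently of C10.

Step 7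
Reactants: 9
Product: 10 tert-butyl(dimethyl){[(2S,3S)-2-methyl-3-[(1E,3S)-3-methylhexa-1,5-dien-1-yl]oxiran-2-yl]methoxy}silane
Conditions: TBSCl, imidazole, CH2Cl2, 0 °C to rt
Reagents that add atoms: tert-butyldimethylsilyl chloride, CC(C)(C)[Si](C)(C)Cl
Why: Silylation removes the free hydroxyl that would otherwise bind the copper Lewis acid or open the oxirane (Payne-type) in the next step.

Step 8
Reactants: 10
Product: 11 tert-butyl(dimethyl){[(2R)-2-methyl-5-[(2S)-pent-4-en-2-yl]-2,5-dihydrofuran-2-yl]methoxy}silane (both epimers at the new ring carbon C1)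
Conditions: Cu(hfacac)2 (copper bis(hexafluoroacetylacetonate), 5 mol %), toluene, 150 °C, sealed tube
Reagents that add atoms: none
Why: The divalent-copper Lewis acid binds the oxirane oxygen and heterolyses the strained allylic C3–O bond to a copper alkoxide on C4 and an allyl cation over C3–C2–C1; the alkoxide oxygen, which stays on C4 throughout, then collapses on the cation terminus C1, so that the three-membered ring (O, C4, C3) grows by the two vinyl carbons into the five-membered ring (O, C4, C3, C2, C1) with release of the oxirane strain. The closest known reaction type is the Cu(hfacac)2-catalysed rearrangement of vinyl oxiranes to 2,5-dihydrofurans. The one ring closed is the 2,5-dihydrofuran, by C–O bond formation of an alkoxide onto the terminus of the adjacent allyl cation (formally 5-endo-trig, here an ion-pair collapse for which E and Z vinyl oxiranes converge). The new stereocentre C1 is not controlled and need not be, because it becomes sp2 in step 9, while C4 keeps the configuration set in step 6 because its C–O bond is never broken. The selectivity needed is ionization of the allylic C3–O bond rather than the tertiary C4–O bond, secured by allyl stabilization and by the inductively destabilizing CH2OSi group on C4, together with inertness of the isolated terminal alkene and the silyl ether towards the catalyst.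

Step 9
Reactants: 11
Product: 13 (2S)-2-({[tert-butyl(dimethyl)silyl]oxy}methyl)-2-methyl-5-[(2S)-pent-4-en-2-yl]furan-3(2H)-one, via allylic hydroperoxide 12 (not isolated)
Conditions: O2, tetraphenylporphyrin (cat.), visible light, Ac2O, pyridine, DMAP (cat.), CH2Cl2, 0 °C to rt
Reagents that add atoms: dioxygen, O=O
Why: Schenck ene reaction – singlet oxygen at the cis-disubstituted C2=C3 bond can only abstract the C1–H (C4 carries no hydrogen), which places the hydroperoxide on C3 and moves the double bond to C1=C2, and in situ acetylation with Kornblum–DeLaMare-type elimination gives the C3 ketone, a vinylogous ester that is inert to further singlet oxygen, as is the monosubstituted terminal alkene.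

Step 10
Reactants: 13
Product: 14 (2S)-2-(hydroxymethyl)-2-methyl-5-[(2S)-pent-4-en-2-yl]furan-3(2H)-one
Conditions: HF·pyridine, pyridine, THF, 0 °C to rt
Reagents that add atoms: none
Why: Desilylation under mildly acidic fluoride conditions frees the neopentylic alcohol without exposing the β-hydroxy ketone to base (retro-aldol loss of formaldehyde).

Step 11
Reactants: 14
Product: 15 (2S)-2-methyl-3-oxo-5-[(2S)-pent-4-en-2-yl]-2,3-dihydrofuran-2-carbaldehyde
Conditions: Dess–Martin periodinane, pyridine, CH2Cl2, 0 °C
Reagents that add atoms: none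
Why: Dess–Martin oxidation gives the non-enolizable α-formyl ketone under neutral conditions, which avoids deformylation.

Step 12
Reactants: 15; 16 3,4-dibromofuran-2(5H)-one
Product: 18 3,4-dibromo-5-[{[tert-butyl(dimethyl)silyl]oxy}{(2S)-2-methyl-3-oxo-5-[(2S)-pent-4-en-2-yl]-2,3-dihydrofuran-2-yl}methyl]furan-2(5H)-one (mixture at the new centres C5/C6), via silyloxyfuran 17 (not isolated)
Conditions: 16, TBSOTf (1.3 equiv), i-Pr2NEt, CH2Cl2, 0 °C; then 15, −78 to −40 °C
Reagents that add atoms: tert-butyldimethylsilyl trifluoromethanesulfonate, CC(C)(C)[Si](C)(C)OS(=O)(=O)C(F)(F)F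
Why: Vinylogous Mukaiyama aldol – the preformed 2-silyloxyfuran adds through its γ-carbon (C6) to the activated aldehyde with silyl transfer to the aldolate oxygen, the furanone meeting the amine/triflate pair only at low temperature so that its C10 γ-proton is not removed; the two new stereocentres (C5, C6) are not controlled beyond a Felkin-type bias and are both erased in step 17.

Step 13
Reactants: 18
Product: 20 (3S)-3-[(5S)-5-{(3,4-dibromo-5-oxo-2,5-dihydrofuran-2-yl)[(tert-butyldimethylsilyl)oxy]methyl}-5-methyl-4-oxo-4,5-dihydrofuran-2-yl]butanal, via vicinal diol 19 (not isolated)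
Conditions: OsO4 (2 mol %), NaIO4 (4 equiv), 2,6-lutidine, 1,4-dioxane/H2O (3:1), rt
Reagents that add atoms: osmium tetroxide, O=[Os](=O)(=O)=O; sodium periodate, [Na+].[O-]I(=O)(=O)=O
Why: Lemieux–Johnson cleavage – OsO4, continuously reoxidized by periodate, should dihydroxylate the monosubstituted alkene in preference to the push–pull furanone alkene and the tetrasubstituted dibromoalkene, and periodate cleaves the diol to the C8 aldehyde.

Step 14
Reactants: 20
Product: 21 bridged tricyclic carbinol (4S,8S,10S): C7 of the bromobutenolide bonded to C8, 8-OH, 11-Br, C5–OTBS, C6–H (C5/C6 mixture)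
Conditions: CrCl2 (8 equiv), NiCl2 (10 mol %), degassed DMSO/THF (3:1), 0.002 M, rt
Reagents that add atoms: none
Why: Nozaki–Hiyama–Kishi reaction – zerovalent nickel should insert into the more electrophilic β-C7–Br bond (a vinylogous acyl bromide) rather than the α-C11–Br bond, and the trivalent vinylchromium adds to the aldehyde to close the nine-membered oxacycle (9-exo-trig), a closure of the kind known for bridged oxonenes, with C8 set by substrate control of the folded chain (see remark).

Step 15
Reactants: 22 4-methylfuran-2(5H)-one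
Product: 25 (2Z)-4-{[tert-butyl(dimethyl)silyl]oxy}-3-methylbut-2-enoic acid, via potassium hydroxy carboxylate 23 (not isolated), via bis-silyl derivative 24 (not isolated)
Conditions: KOH (1.0 equiv), MeOH/H2O, rt, evaporate; TBSCl (2.4 equiv), imidazole, DMF, rt; then K2CO3, MeOH/THF/H2O, 0 °C; KHSO4 to pH 4
Reagents that add atoms: potassium hydroxide, [K+].[OH-]; tert-butyldimethylsilyl chloride, CC(C)(C)[Si](C)(C)Cl
Why: Saponification – hydroxide adds to the lactone carbonyl and supplies the second carboxylate oxygen while the ring fixes the Z geometry, and silylation of both oxygens followed by selective cleavage of the labile silyl ester gives the protected acid, which cannot relactonize.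

Step 16
Reactants: 21; 25
Product: 27 C8 (2Z)-4-(tert-butyldimethylsilyloxy)-3-methylbut-2-enoate of 21, via mixed anhydride 26 (not isolated)
Conditions: 25, 2,4,6-trichlorobenzoyl chloride, Et3N, THF, 0 °C to rt; then 21, DMAP, toluene, rt
Reagents that add atoms: none
Why: Yamaguchi esterification through the mixed 2,4,6-trichlorobenzoic anhydride acylates the hindered secondary C8 alcohol with retention and at the same time blocks this hydroxyl from translactonizing onto C12.

Step 17
Reactants: 27
Product: 28 ylidene lactone: 11-bromo compound with C5=C6 (C4 cis to C7), side-chain hydroxyl as TBS ether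
Conditions: DBU, CH2Cl2, 0 °C
Reagents that add atoms: none
Why: E1cB elimination – DBU removes the acidic γ-proton (C6–H) of the dibromobutenolide and the 2-oxidofuran expels the C5 silanolate, and because C4 and C7 are already tied into the nine-membered ring the new C5=C6 bond should form cis within the ring, i.e. with C4 cis to C7 as in the target.

Step 18
Reactants: 28; 29 (tributylstannyl)methanol
Product: 30 13-hydroxy compound (C11–CH2OH)
Conditions: Pd2(dba)3 (5 mol %), AsPh3 (20 mol %), 1,4-dioxane, 80 °C
Reagents that add atoms: none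
Why: Migita–Kosugi–Stille coupling – zerovalent palladium inserts into the remaining activated α-C11–Br bond of the enoate and transfers the hydroxymethyl group from tin, which installs C13.

Step 19
Reactants: 30
Product: 31 13-acetate, side-chain TBS ether
Conditions: Ac2O, pyridine, DMAP (cat.), CH2Cl2, 0 °C
Reagents that add atoms: acetic anhydride, CC(=O)OC(C)=O
Why: Standard acylation of the only free (primary allylic) hydroxyl.

Step 20
Reactants: 31
Product: 32 target CNP0269057.1
Conditions: HF·pyridine, pyridine, THF, 0 °C
Reagents that add atoms: none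
Why: Buffered HF·pyridine should cleave the primary allylic silyl ether while the mildly acidic, non-nucleophilic medium leaves the acetate, the enol lactone and the lactonization-prone Z-γ-hydroxy enoate untouched.

**Compound list**

1 | (R)-4-benzyl-3-propanoyl-1,3-oxazolidin-2-one | CCC(=O)N1[C@H](Cc2ccccc2)COC1=O | starting material
2 | allyl iodide | C=CCI | starting material
3 | (R)-4-benzyl-3-[(2S)-2-methylpent-4-enoyl]-1,3-oxazolidin-2-one | C=CC[C@H](C)C(=O)N1[C@H](Cc2ccccc2)COC1=O | intermediate
4 | (2S)-2-methylpent-4-en-1-ol | OC[C@@H](C)CC=C | intermediate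
5 | (2S)-2-methylpent-4-enal | O=C[C@@H](C)CC=C | intermediate
6 | ethyl (2E)-4-(diethoxyphosphoryl)-2-methylbut-2-enoate | CCOC(=O)/C(C)=C/CP(=O)(OCC)OCC | starting material
7 | ethyl (2E,4E,6S)-2,6-dimethylnona-2,4,8-trienoate | CCOC(=O)/C(C)=C/C=C/[C@@H](C)CC=C | intermediate
8 | (2E,4E,6S)-2,6-dimethylnona-2,4,8-trien-1-ol | OC/C(C)=C/C=C/[C@@H](C)CC=C | intermediate
9 | [(2S,3S)-2-methyl-3-[(1E,3S)-3-methylhexa-1,5-dien-1-yl]oxiran-2-yl]methanol | OC[C@]1(C)O[C@H]1/C=C/[C@@H](C)CC=C | intermediate
10 | TBS ether of 9 | CC(C)(C)[Si](C)(C)OC[C@]1(C)O[C@H]1/C=C/[C@@H](C)CC=C | intermediate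
11 | tert-butyl(dimethyl){[(2R)-2-methyl-5-[(2S)-pent-4-en-2-yl]-2,5-dihydrofuran-2-yl]methoxy}silane (C1 epimers) | CC(C)(C)[Si](C)(C)OC[C@]1(C)OC([C@@H](C)CC=C)C=C1 | intermediate
12 | C3 hydroperoxide: tert-butyl{[(2S)-3-hydroperoxy-2-methyl-5-[(2S)-pent-4-en-2-yl]-2,3-dihydrofuran-2-yl]methoxy}dimethylsilane | CC(C)(C)[Si](C)(C)OC[C@]1(C)OC([C@@H](C)CC=C)=CC1OO | intermediate (not isolated)
13 | (2S)-2-({[tert-butyl(dimethyl)silyl]oxy}methyl)-2-methyl-5-[(2S)-pent-4-en-2-yl]furan-3(2H)-one | CC(C)(C)[Si](C)(C)OC[C@]1(C)OC([C@@H](C)CC=C)=CC1=O | intermediate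
14 | (2S)-2-(hydroxymethyl)-2-methyl-5-[(2S)-pent-4-en-2-yl]furan-3(2H)-one | OC[C@]1(C)OC([C@@H](C)CC=C)=CC1=O | intermediate
15 | (2S)-2-methyl-3-oxo-5-[(2S)-pent-4-en-2-yl]-2,3-dihydrofuran-2-carbaldehyde | O=C[C@]1(C)OC([C@@H](C)CC=C)=CC1=O | intermediate
16 | 3,4-dibromofuran-2(5H)-one | O=C1OCC(Br)=C1Br | starting material
17 | tert-butyl[(3,4-dibromofuran-2-yl)oxy]dimethylsilane | CC(C)(C)[Si](C)(C)Oc1occ(Br)c1Br | intermediate (not isolated)
18 | vinylogous aldol adduct (C5–OTBS, C6–H; mixture at C5/C6) | CC(C)(C)[Si](C)(C)OC(C1OC(=O)C(Br)=C1Br)[C@]2(C)OC([C@@H](C)CC=C)=CC2=O | intermediate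
19 | terminal 1,2-diol of 18 | CC(C)(C)[Si](C)(C)OC(C1OC(=O)C(Br)=C1Br)[C@]2(C)OC([C@@H](C)CC(O)CO)=CC2=O | intermediate (not isolated)
20 | C8 aldehyde: (3S)-3-[(5S)-5-{(3,4-dibromo-5-oxo-2,5-dihydrofuran-2-yl)[(tert-butyldimethylsilyl)oxy]methyl}-5-methyl-4-oxo-4,5-dihydrofuran-2-yl]butanal | CC(C)(C)[Si](C)(C)OC(C1OC(=O)C(Br)=C1Br)[C@]2(C)OC([C@@H](C)CC=O)=CC2=O | intermediate
21 | bridged tricyclic carbinol (4S,8S,10S), 8-OH, 11-Br, C5–OTBS, C6–H | BrC1=C2C(C(O[Si](C)(C)C(C)(C)C)[C@]3(C)OC(=CC3=O)[C@@H](C)C[C@@H]2O)OC1=O | intermediate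
22 | 4-methylfuran-2(5H)-one | CC1=CC(=O)OC1 | starting material
23 | potassium (2Z)-4-hydroxy-3-methylbut-2-enoate | [K+].[O-]C(=O)/C=C(/C)CO | intermediate (not isolated)
24 | tert-butyldimethylsilyl (2Z)-4-(tert-butyldimethylsilyloxy)-3-methylbut-2-enoate | CC(C)(C)[Si](C)(C)OC(=O)/C=C(/C)CO[Si](C)(C)C(C)(C)C | intermediate (not isolated)
25 | (2Z)-4-{[tert-butyl(dimethyl)silyl]oxy}-3-methylbut-2-enoic acid | OC(=O)/C=C(/C)CO[Si](C)(C)C(C)(C)C | intermediate
26 | mixed anhydride of 25 with 2,4,6-trichlorobenzoic acid | O=C(OC(=O)/C=C(/C)CO[Si](C)(C)C(C)(C)C)c1c(Cl)cc(Cl)cc1Cl | intermediate (not isolated)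
27 | C8 ester of 21 with acid 25 | BrC1=C2C(C(O[Si](C)(C)C(C)(C)C)[C@]3(C)OC(=CC3=O)[C@@H](C)C[C@@H]2OC(=O)/C=C(/C)CO[Si](C)(C)C(C)(C)C)OC1=O | intermediate
28 | ylidene lactone, 11-bromo, side-chain TBS ether | BrC1=C2/C(=C\[C@]3(C)OC(=CC3=O)[C@@H](C)C[C@@H]2OC(=O)/C=C(/C)CO[Si](C)(C)C(C)(C)C)OC1=O | intermediate
29 | (tributylstannyl)methanol | CCCC[Sn](CCCC)(CCCC)CO | starting material
30 | 13-hydroxy compound, side-chain TBS ether | OCC1=C2/C(=C\[C@]3(C)OC(=CC3=O)[C@@H](C)C[C@@H]2OC(=O)/C=C(/C)CO[Si](C)(C)C(C)(C)C)OC1=O | intermediate
31 | 13-acetate, side-chain TBS ether | CC(=O)OCC1=C2/C(=C\[C@]3(C)OC(=CC3=O)[C@@H](C)C[C@@H]2OC(=O)/C=C(/C)CO[Si](C)(C)C(C)(C)C)OC1=O | intermediate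
32 | CNP0269057.1 | CC(=O)OCC1=C2/C(=C\[C@]3(C)OC(=CC3=O)[C@@H](C)C[C@@H]2OC(=O)/C=C(/C)CO)OC1=O | target

**Summary**

Total step count: 20. Longest linear sequence: 19 steps (steps 1–14 and 16–20; step 15 is the side-chain branch).

**Steps most likely to fail**

Step 14 (nine-membered ring closure). The two faces of the C8 aldehyde may be poorly differentiated, or the 8R carbinol may prevail; nickel may also insert into the α-C11–Br bond. The fallback replaces substrate control at C8 by reagent control. It sets out from 21 as obtained (mixture of C8 epimers): Dess–Martin oxidation should give the C8 ketone F1, and Corey–Bakshi–Shibata reduction (BH3·SMe2, (R)-2-methyl-CBS-oxazaborolidine, with the butenolide carbon C7 as the large group) should return the 8S alcohol. It comes back to the route at 21.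

Step 9 (oxidation to the furanone). The ene reaction of the cis-disubstituted alkene may be slow, and the enol-ether hydroperoxide 12 may be consumed by a second singlet-oxygen addition before it is dehydrated. The fallback is a radical allylic oxidation. It sets out from 11 with t-BuOOH and Rh2(cap)4 (dirhodium tetracaprolactamate), K2CO3, CH2Cl2, rt: the doubly activated C1–H is abstracted, the allyl radical is captured at the less hindered C3 as the mixed tert-butyl peroxide F2 (not isolated), and loss of tert-butanol should give the ketone directly. It comes back to the route at 13.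

Step 8 (ring expansion). Lewis-acid ionization may be diverted to a hydride shift (carbonyl isomers) or to proton loss from the allyl cation (trienes), or may touch the tertiary C4–O bond. The fallback replaces Lewis-acid ionization by a nucleophile relay. It sets out from 10: MgI2 in Et2O at −40 °C should open the vinyl oxirane by SN2′ attack of iodide at C1 to the allylic iodo alcohol F3 (its E/Z and 1,3-isomers equilibrate through iodide), and K2CO3 in MeCN should close the C4 alkoxide onto C1 by SN2 displacement, again without touching the C4–O bond. It comes back to the route at 11.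

Further compounds
F1 | step 14 | C8 ketone of 21 (4S,10S; 11-Br, C5–OTBS, C6–H) | BrC1=C2C(C(O[Si](C)(C)C(C)(C)C)[C@]3(C)OC(=CC3=O)[C@@H](C)CC2=O)OC1=O
F2 | step 9 | tert-butyl{[(2S)-3-(tert-butylperoxy)-2-methyl-5-[(2S)-pent-4-en-2-yl]-2,3-dihydrofuran-2-yl]methoxy}dimethylsilane | CC(C)(C)[Si](C)(C)OC[C@]1(C)OC([C@@H](C)CC=C)=CC1OOC(C)(C)C
F3 | step 8 | (2R,3Z,6S)-1-{[tert-butyl(dimethyl)silyl]oxy}-5-iodo-2,6-dimethylnona-3,8-dien-2-ol (C5 epimers) | CC(C)(C)[Si](C)(C)OC[C@](C)(O)/C=C\C(I)[C@@H](C)CC=C
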